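**Retrosynthetic overview**

1. The target is one pyrrole ring (N1, C2–C5) with CHO on C2 and n‑C19H39 on C5. These two α‑carbons are 1,4‑related, so cutting N1–C2 and N1–C5 (Paal–Knorr) exposes a masked 1,2,5‑tricarbonyl, 1,1‑dimethoxytetracosane‑2,5‑dione.
2. In the same operation the C4–C5 bond is cut by acyl‑anion (Stetter) logic. C5 with the whole C19 chain is icosanal, C2–C3–C4 with the formyl carbon is 1,1‑dimethoxybut‑3‑en‑2‑one, and N1 is ammonia.
3. One pot therefore joins three components (C20 aldehyde, C4 enone acetal, NH3) around the pyrrole core. This parallels the Maillard‑type formation of 2‑formylpyrroles from 3‑deoxyosone‑like 1,2,5‑tricarbonyls and amines.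
4. Precursors: icosanal by oxidation of 1‑icosanol; the enone from methyl dimethoxyacetate via the Weinreb amide and vinyl Grignard addition.
5. Ring order: the pyrrole is the only ring and is closed last; the formyl group is unveiled from its acetal in the same pot.

Key step: step 4

Remark on the chemistry: the target has no stereocentre and no stereogenic double bond, so "single enantiomer" is taken to mean the achiral compound as drawn; no stereocontrol is needed.

**Step 1**
Reactants: 1 1‑icosanol
Product: 2 icosanal
Conditions: TEMPO (10 mol%), PhI(OAc)2 (1.1 equiv), CH2Cl2, rt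
Reagents that add atoms: none
Why: Oxoammonium (TEMPO/PhI(OAc)2) oxidation of a primary alcohol should stop at the aldehyde in the absence of water.

**Step 2**
Reactants: 3 methyl 2,2‑dimethoxyacetate
Product: 4 N,2,2‑trimethoxy‑N‑methylacetamide
Conditions: MeNH(OMe)·HCl (1.5 equiv), i‑PrMgCl (3.0 equiv), THF, −20 to 0 °C; aq. NH4Cl
Reagents that add atoms: N,O‑dimethylhydroxylamine hydrochloride, CNOC.Cl
Why: Weinreb amide formation by acyl substitution of the activated ester with the chloromagnesium amide; the acetal is inert to base.

**Step 3**
Reactants: 4 N,2,2‑trimethoxy‑N‑methylacetamide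
Product: 5 1,1‑dimethoxybut‑3‑en‑2‑one
Conditions: CH2=CHMgBr (1.3 equiv), THF, −78 to 0 °C; inverse quench into cold 1 M HCl/Et2O; used at once as a BHT‑stabilised solution
Reagents that add atoms: vinylmagnesium bromide, C=C[Mg]Br
Why: Weinreb ketone synthesis, in which the magnesium chelate of the tetrahedral adduct prevents a second addition and the acidic inverse quench protonates the released amine before it can add to the enone.

**Step 4**
Reactants: 2 icosanal; 5 1,1‑dimethoxybut‑3‑en‑2‑one
Product: 8 5‑nonadecyl‑1H‑pyrrole‑2‑carbaldehyde, via 1,1‑dimethoxytetracosane‑2,5‑dione 6 (not isolated), via 2‑(dimethoxymethyl)‑5‑nonadecyl‑1H‑pyrrole 7 (not isolated)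
Conditions: (i) 3‑benzyl‑5‑(2‑hydroxyethyl)‑4‑methylthiazolium chloride (20 mol%), Et3N (0.6 equiv), 1,4‑dioxane, 75 °C, slow addition of 5; (ii) NH4OAc (10 equiv), MeOH, 55 °C; (iii) AcOH/H2O (1:1), THF, rt to 40 °C
Reagents that add atoms: ammonium acetate, [NH4+].CC(=O)[O-]; water, O
Why: The thiazolium‑derived carbene adds to icosanal to give a nucleophilic enaminol (acyl‑anion equivalent) that adds 1,4 to enone 5, forming the bond between the future pyrrole C5 (the aldehyde carbon, which brings the whole nonadecyl chain) and C4 and releasing the catalyst and the 1,4‑diketone 6 (Stetter reaction; closest precedent is the thiazolium‑catalysed addition of unbranched aliphatic aldehydes to methyl vinyl ketone). Ammonia then condenses with one ketone of 6 to a hemiaminal/enamine whose nitrogen attacks the second carbonyl in a 5‑exo‑trig closure, and loss of two molecules of water aromatises the ring to pyrrole 7 (Paal–Knorr synthesis, as applied to 1,1‑dialkoxy‑2,5‑diones for other 2‑formylpyrroles). No stereocentre is formed. The selectivity needed is conjugate over 1,2‑addition of the acyl anion (acyloin formation with a second aldehyde or with the activated ketone of 5); the 1,2‑additions are reversible under the catalyst whereas the Stetter addition is not, and slow addition of 5 limits its polymerisation. Regiochemistry needs no control, because the 1,4‑relationship of the carbonyl groups in 6 places the chain on C5 and the formyl carbon on C2 whichever ketone reacts first, and the dimethyl acetal keeps the formyl carbon out of imidazole‑ or pyrazine‑forming reactions of a free 1,2‑dicarbonyl with ammonia. The pyrrol‑2‑yl acetal of 7 ionises readily through an azafulvenium ion, so aqueous acetic acid should release the aldehyde of 8, which is acid‑stable as a vinylogous formamide.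

**Compound list**

1 | 1‑icosanol | CCCCCCCCCCCCCCCCCCCCO | starting material
2 | icosanal | CCCCCCCCCCCCCCCCCCCC=O | intermediate
3 | methyl 2,2‑dimethoxyacetate | COC(OC)C(=O)OC | starting material
4 | N,2,2‑trimethoxy‑N‑methylacetamide | COC(OC)C(=O)N(C)OC | intermediate
5 | 1,1‑dimethoxybut‑3‑en‑2‑one | C=CC(=O)C(OC)OC | intermediate
6 | 1,1‑dimethoxytetracosane‑2,5‑dione | CCCCCCCCCCCCCCCCCCCC(=O)CCC(=O)C(OC)OC | intermediate (not isolated)
7 | 2‑(dimethoxymethyl)‑5‑nonadecyl‑1H‑pyrrole | CCCCCCCCCCCCCCCCCCCc1ccc(C(OC)OC)[nH]1 | intermediate (not isolated)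
8 | 5‑nonadecyl‑1H‑pyrrole‑2‑carbaldehyde | CCCCCCCCCCCCCCCCCCCc1ccc(C=O)[nH]1 | target

**Step count and risks**

Total step count: 4 (compounds 6 and 7 are not isolated).
Longest linear sequence: 3 steps (3 → 4 → 5 → 8); the other branch is 2 steps (1 → 2 → 8).

Steps most likely to fail:

1. Step 4 (key step). The conjugate acyl transfer may be outrun by acyloin self‑condensation of the aldehyde or by carbene/base‑induced polymerisation of the enone. The acetal pyrrole may also oligomerise through azafulvenium ions before it is hydrolysed. Fallback, from 2 to 8: the formyl carbon is no longer carried through the ring synthesis but introduced afterwards by electrophilic substitution. The Grignard reagent of 2‑(2‑bromoethyl)‑1,3‑dioxolane (Mg, THF) should add to icosanal 2 to give racemic 1‑(1,3‑dioxolan‑2‑yl)docosan‑3‑ol F1. Dess–Martin oxidation should give the γ‑keto acetal 1‑(1,3‑dioxolan‑2‑yl)docosan‑3‑one F2. Paal–Knorr condensation with NH4OAc in aqueous AcOH, with the dioxolane opened in the pot, should give 2‑nonadecyl‑1H‑pyrrole F3. Vilsmeier–Haack formylation (POCl3, DMF, 0 °C; aq. NaOAc) at the free α‑position C5 should then give 8.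

2. Step 3. The liberated N,O‑dimethylhydroxylamine or a second equivalent of the Grignard reagent may add in conjugate fashion during the quench, and the small enone may polymerise or be lost on concentration. Fallback, from 4 back to 5: the enone is replaced by a storable Mannich base that releases it only in the flask of step 4. MeMgBr (THF, 0 °C) should convert Weinreb amide 4 into 1,1‑dimethoxypropan‑2‑one F4. Kinetic enolisation on the methyl side (LDA, THF, −78 °C) and trapping with dimethylmethyleneiminium iodide should give 4‑(dimethylamino)‑1,1‑dimethoxybutan‑2‑one F5. F5 is charged into step 4 in place of 5, where Et3N at 75 °C should eliminate dimethylamine and generate 5 at low stationary concentration (Stetter reaction with a Mannich base as vinyl ketone surrogate). The route is rejoined at 5.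

3. Step 2. i‑PrMgCl may attack the activated ester carbonyl in competition with the magnesium amide, or the acyl substitution may stall. Fallback, from 3 to 5: the Weinreb amide is avoided and the ketone oxidation level is reached by oxidation. DIBAL‑H (1.05 equiv, CH2Cl2, −78 °C) should reduce ester 3 to 2,2‑dimethoxyacetaldehyde F6, held as its aluminium hemiacetal and treated in the same flask with vinylmagnesium bromide to give racemic 1,1‑dimethoxybut‑3‑en‑2‑ol F7. Oxidation of this allylic alcohol with activated MnO2 (CH2Cl2, rt) should give 5.

**Further compounds**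

F1 | step 4 | 1‑(1,3‑dioxolan‑2‑yl)docosan‑3‑ol (racemic) | CCCCCCCCCCCCCCCCCCCC(O)CCC1OCCO1
F2 | step 4 | 1‑(1,3‑dioxolan‑2‑yl)docosan‑3‑one | CCCCCCCCCCCCCCCCCCCC(=O)CCC1OCCO1
F3 | step 4 | 2‑nonadecyl‑1H‑pyrrole | CCCCCCCCCCCCCCCCCCCc1ccc[nH]1
F4 | step 3 | 1,1‑dimethoxypropan‑2‑one | CC(=O)C(OC)OC
F5 | step 3 | 4‑(dimethylamino)‑1,1‑dimethoxybutan‑2‑one | CN(C)CCC(=O)C(OC)OC
F6 | step 2 | 2,2‑dimethoxyacetaldehyde | COC(OC)C=O
F7 | step 2 | 1,1‑dimethoxybut‑3‑en‑2‑ol (racemic) | C=CC(O)C(OC)OC
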